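**Plan**

1. Retrosynthesis: the lactone enol ether is unmasked last; ring A (the pyran) is cut at O2–C3 (enol oxygen onto an alkyne) and C1–C8a (one-carbon formyl unit), the side chain at C4–C4a (Sonogashira), and C5–Cl and the C4a oxygen lead back to a cyclohexane-1,3-dione.
2. Ring B (C4a, C5, C6, C7, C8, C8a, isochromene numbering) is cut at C7–C8 and C5–C6: C7 with its CH3, OH and acyl carbon C6 is a lactic acid carbon bonded to C8, and C4a–C5–C6 is a masked 1,3-dione, so ring B is a lactate dioxolanone enolate plus a lactonyl methyl enone.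
3. Forward order: lactone ring (Claisen, lactonisation), enone (Heck), ring B (Michael–Claisen), then Cl, triflate and dienyne, ring A (gold 6-endo cyclisation), fluoride deprotection.
4. Stereochemistry: C7 from (R)-lactic acid, relayed through the tert-butyl acetal with retention; C8 from the facial pairing in the Michael addition; C6′ from ethyl (S)-3-hydroxybutanoate; side-chain C5 from (S)-2-methylbutan-1-ol; both side-chain alkenes E from Wittig and HWE olefinations.

Key step: step 6

Remark on the chemistry: C3′ of the 2,4-dioxo-lactone lies between two carbonyls and epimerises through its enol, so the (3′R) keto form drawn is taken to be the form reached at equilibrium and is not set by a separate step.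
Abbreviation: Lac = (6S)-6-methyl-2-oxo-4-[2-(trimethylsilyl)ethoxy]-5,6-dihydro-2H-pyran-3-yl. Primed locants refer to the lactone, unprimed ring locants in the comments to the isochromene core of the target.

Step 1
Reactants: 1 (R)-lactic acid; 2 pivaldehyde
Product: 3 (2R,5R)-2-tert-butyl-5-methyl-1,3-dioxolan-4-one (cis)
Conditions: p-TsOH·H2O (cat.), H2SO4 (cat.), pentane, reflux, Dean–Stark; recrystallisation from pentane, −78 °C
Reagents that add atoms: none
Why: Acid-catalysed acetalisation with water removal (Seebach dioxolanone) should give mainly the cis acetal, purified by crystallisation, whose acetal carbon is set under thermodynamic control by the lactate centre and later relays it.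

Step 2
Reactants: 4 ethyl (S)-3-hydroxybutanoate
Product: 6 (S)-4-hydroxy-6-methyl-5,6-dihydro-2H-pyran-2-one, via tert-butyl (S)-5-hydroxy-3-oxohexanoate 5 (not isolated)
Conditions: t-BuOAc, LDA (3.5 equiv each), THF, −78 → −20 °C; aq. NH4Cl; crude 5, TFA, CH2Cl2, rt
Reagents that add atoms: tert-butyl acetate, CC(=O)OC(C)(C)C
Why: Crossed Claisen condensation with excess lithium tert-butyl acetate enolate, then acid-induced loss of the tert-butyl group and lactonisation, is the standard entry to 6-substituted 4-hydroxy-5,6-dihydropyran-2-ones and leaves the carbinol centre C6′ untouched.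

Step 3
Reactants: 6 (S)-4-hydroxy-6-methyl-5,6-dihydro-2H-pyran-2-one
Product: 7 (S)-6-methyl-4-[2-(trimethylsilyl)ethoxy]-5,6-dihydro-2H-pyran-2-one
Conditions: Me3SiCH2CH2OH, PPh3, DIAD, THF, 0 °C → rt
Reagents that add atoms: 2-(trimethylsilyl)ethanol, C[Si](C)(C)CCO
Why: Mitsunobu O-alkylation of the acidic enol should give the 4-alkoxy-dihydropyranone regioselectively, and the 2-(trimethylsilyl)ethyl enol ether masks the β-keto lactone until the final fluoride step.

Step 4
Reactants: 7 (S)-6-methyl-4-[2-(trimethylsilyl)ethoxy]-5,6-dihydro-2H-pyran-2-one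
Product: 8 (S)-3-bromo-6-methyl-4-[2-(trimethylsilyl)ethoxy]-5,6-dihydro-2H-pyran-2-one
Conditions: NBS, CH2Cl2, 0 °C → rt
Reagents that add atoms: N-bromosuccinimide, O=C1CCC(=O)N1Br
Why: Electrophilic bromination of the β-alkoxy enoate at its nucleophilic α-carbon C3′ (Br+ addition, then loss of H+).

Step 5
Reactants: 8 (S)-3-bromo-6-methyl-4-[2-(trimethylsilyl)ethoxy]-5,6-dihydro-2H-pyran-2-one
Product: 9 (S,E)-6-methyl-3-(3-oxobut-1-en-1-yl)-4-[2-(trimethylsilyl)ethoxy]-5,6-dihydro-2H-pyran-2-one
Conditions: methyl vinyl ketone, Pd(OAc)2 (5 mol%), P(o-tol)3 (10 mol%), Et3N, DMF, 80 °C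
Reagents that add atoms: methyl vinyl ketone, CC(=O)C=C
Why: Mizoroki–Heck coupling of the vinyl bromide with the enone, in which syn insertion and syn β-hydride elimination should give the (E)-alkene.

Step 6
Reactants: 3 (2R,5R)-2-tert-butyl-5-methyl-1,3-dioxolan-4-one; 9 (S,E)-6-methyl-3-(3-oxobut-1-en-1-yl)-4-[2-(trimethylsilyl)ethoxy]-5,6-dihydro-2H-pyran-2-one
Product: 12 (4S,5R)-4-hydroxy-4-methyl-5-Lac-cyclohexane-1,3-dione, via lithium dioxolanone enolate 10 (not isolated), via Michael adduct lithium enolate 11 (not isolated)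
Conditions: LDA (1.25 equiv), 3 (1.3 equiv), THF, −78 °C, 30 min; 9, THF, −78 °C, 2 h; t-BuOH (0.3 equiv), −78 → 0 °C; aq. NH4Cl, pH 3
Reagents that add atoms: none
Why: Proposed new method: the tertiary lithium enolate 10 adds through the face anti to its tert-butyl group to C8 of enone 9 (1,4-addition; any 1,2-aldolate should revert on warming), enolate 11 is equilibrated by the t-BuOH/t-BuOLi shuttle to the terminal CH3 enolate, and this attacks the dioxolanone carbonyl C6, whose hemiacetal alkoxide collapses to pivaldehyde and the C7 alkoxide, which is protonated by the far more acidic 1,3-dione so that the dione enolate is the sink. The closest known reactions are Michael additions of lactate and mandelate dioxolanone enolates to enones and nitroalkenes, the dimedone-type Michael–Claisen synthesis of cyclohexane-1,3-diones and the acylation of enolates by dioxolanone carbonyls; running them in tandem with the acetal ester as acyl donor is the untested part. Ring B closes by 6-exo-trig Claisen attack of C5 on C6 after the intermolecular C7–C8 bond. C7 is fixed by the acetal, whose tert-butyl group shields one enolate face so that the new bond takes the place of the lactate hydrogen (retention); C8 should follow from a lithium-bridged synclinal transition state with the lactonyl group antiperiplanar to the enolate carbon C6 and the enone arm over the ring oxygen instead of next to the C7 methyl, which places the lactonyl group cis to the C7 oxygen. The step needs 1,4- over 1,2-addition and over attack at C4′, acylation at the dioxolanone and not the lactone carbonyl, and one enone face; the first two are secured by the hindered tertiary nucleophile and by the fully substituted push–pull C3′=C4′(OR) unit, which has no acidic C3′–H, blocks C4′ and deactivates the lactone carbonyl against the activated acetal ester, whereas the facial pairing is the least certain element.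

Step 7
Reactants: 12 (4S,5R)-4-hydroxy-4-methyl-5-Lac-cyclohexane-1,3-dione
Product: 13 (5R,6S)-2-chloro-3,6-dihydroxy-6-methyl-5-Lac-cyclohex-2-en-1-one (enol form of the 2-chloro-1,3-dione)
Conditions: NCS (1.0 equiv), CH2Cl2, 0 °C
Reagents that add atoms: N-chlorosuccinimide, O=C1CCC(=O)N1Cl
Why: Electrophilic chlorination of the 1,3-dione at C5, its only strongly nucleophilic carbon, since C3′ of the lactone is fully substituted.

Step 8
Reactants: 13 (5R,6S)-2-chloro-3,6-dihydroxy-6-methyl-5-Lac-cyclohex-2-en-1-one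
Product: 14 (4S,5R)-2-chloro-4-hydroxy-4-methyl-5-Lac-3-oxocyclohex-1-en-1-yl trifluoromethanesulfonate
Conditions: Tf2O (1.05 equiv), Et3N, CH2Cl2, −78 °C
Reagents that add atoms: trifluoromethanesulfonic anhydride, O=S(=O)(OS(=O)(=O)C(F)(F)F)C(F)(F)F
Why: O-sulfonylation of the dione enolate (enol triflate formation) should take place at the C4a oxygen, which is flanked by a CH2 group, whereas the C6 oxygen is shielded by the quaternary C7 and hydrogen-bonded to its hydroxyl, and the hindered tertiary alcohol should not react at −78 °C.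

Step 9
Reactants: 15 (S)-2-methylbutan-1-ol
Product: 17 (S,E)-2,4-dimethylhex-2-enal, via (S)-2-methylbutanal 16 (not isolated)
Conditions: TEMPO (cat.), KBr (cat.), NaOCl, NaHCO3, CH2Cl2/H2O, 0 °C; dried organic phase, Ph3P=C(CH3)CHO, toluene, 80 °C (sealed)
Reagents that add atoms: 2-(triphenylphosphoranylidene)propanal, CC(C=O)=P(c1ccccc1)(c1ccccc1)c1ccccc1
Why: Anelli oxidation gives the configurationally fragile aldehyde, which is used at once in a Wittig reaction with the stabilised formyl ylide; this should give the (E)-enal without exposing the stereocentre to strong base.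

Step 10
Reactants: 17 (S,E)-2,4-dimethylhex-2-enal
Product: 18 trimethyl[(3E,5E,7S)-5,7-dimethylnona-3,5-dien-1-yn-1-yl]silane
Conditions: (EtO)2P(O)CH2C≡CSiMe3, LiHMDS, THF, −78 → 0 °C
Reagents that add atoms: diethyl [3-(trimethylsilyl)prop-2-yn-1-yl]phosphonate, CCOP(=O)(CC#C[Si](C)(C)C)OCC
Why: Horner–Wadsworth–Emmons olefination with the propargylic phosphonate should give mainly the (3E)-enyne, the minor (3Z) isomer being removed by chromatography.

Step 11
Reactants: 18 trimethyl[(3E,5E,7S)-5,7-dimethylnona-3,5-dien-1-yn-1-yl]silane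
Product: 19 (3E,5E,7S)-5,7-dimethylnona-3,5-dien-1-yne
Conditions: K2CO3 (cat.), MeOH, rt
Reagents that add atoms: none
Why: Methanolysis of the alkynyl C–Si bond (protodesilylation) frees the terminal alkyne.

Step 12
Reactants: 14 (4S,5R)-2-chloro-4-hydroxy-4-methyl-5-Lac-3-oxocyclohex-1-en-1-yl trifluoromethanesulfonate; 19 (3E,5E,7S)-5,7-dimethylnona-3,5-dien-1-yne
Product: 20 (5R,6S)-2-chloro-3-[(3E,5E,7S)-5,7-dimethylnona-3,5-dien-1-yn-1-yl]-6-hydroxy-6-methyl-5-Lac-cyclohex-2-en-1-one
Conditions: PdCl2(PPh3)2 (5 mol%), CuI (10 mol%), i-Pr2NEt, THF, rt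
Reagents that add atoms: none
Why: Sonogashira coupling of the β-triflyloxy enone forms C4a–C4; the triflate should react far faster than the vinylic C5–Cl bond, and the hindered tertiary amine does not add to the enone.

Step 13
Reactants: 20 (5R,6S)-2-chloro-3-[(3E,5E,7S)-5,7-dimethylnona-3,5-dien-1-yn-1-yl]-6-hydroxy-6-methyl-5-Lac-cyclohex-2-en-1-one
Product: 22 (4Z,5R,6S)-2-chloro-3-[(3E,5E,7S)-5,7-dimethylnona-3,5-dien-1-yn-1-yl]-6-hydroxy-4-(hydroxymethylidene)-6-methyl-5-Lac-cyclohex-2-en-1-one, via dimethylaminomethylene enone 21 (not isolated)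
Conditions: t-BuOCH(NMe2)2, toluene, 60 °C, N2 sweep; then 1 M HCl, THF, 0 °C
Reagents that add atoms: tert-butoxybis(dimethylamino)methane, CN(C)C(OC(C)(C)C)N(C)C; water, O
Why: Vinylogous aminomethylenation with Bredereck's reagent at C8a, the most acidic C–H (γ to C6=O, with C7 quaternary), should give the push–pull dienamine, and hydrolysis of its iminium form in cold dilute acid gives the hydroxymethylene compound without touching the enol ether or the tertiary alcohol.

Step 14
Reactants: 22 (4Z,5R,6S)-2-chloro-3-[(3E,5E,7S)-5,7-dimethylnona-3,5-dien-1-yn-1-yl]-6-hydroxy-4-(hydroxymethylidene)-6-methyl-5-Lac-cyclohex-2-en-1-one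
Product: 23 (7S,8R)-5-chloro-3-[(1E,3E,5S)-3,5-dimethylhepta-1,3-dien-1-yl]-7-hydroxy-7-methyl-8-Lac-7,8-dihydro-6H-isochromen-6-one
Conditions: Ph3PAuNTf2 (5 mol%), CH2Cl2, rt
Reagents that add atoms: none
Why: Gold(I)-catalysed 6-endo-dig cycloisomerisation of the enol oxygen onto the alkyne closes ring A; attack at C3 should be preferred because C3 is the δ-terminus of the ynenone and carries the cation-stabilising dienyl group, as in cycloisomerisations of o-alkynyl carbonyl compounds to isochromenylium salts.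

Step 15
Reactants: 23 (7S,8R)-5-chloro-3-[(1E,3E,5S)-3,5-dimethylhepta-1,3-dien-1-yl]-7-hydroxy-7-methyl-8-Lac-7,8-dihydro-6H-isochromen-6-one
Product: 24 (7S,8S)-5-chloro-3-[(1E,3E,5S)-3,5-dimethylhepta-1,3-dien-1-yl]-7-hydroxy-7-methyl-8-[(3R,6S)-6-methyl-2,4-dioxooxan-3-yl]-7,8-dihydro-6H-isochromen-6-one (CNP0584120.1)
Conditions: TBAF, AcOH (1:1), THF, 0 °C → rt; pH 4 buffer
Reagents that add atoms: none
Why: Fluoride attack on silicon fragments the 2-(trimethylsilyl)ethyl enol ether (β-elimination) under buffered conditions that should spare the azaphilone chromophore and the tertiary α-ketol, and the freed 2,4-dioxo-lactone settles at C3′ through its enol; the change of the C8 descriptor from R to S is a priority change only.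

**Compound list**

1 | (R)-lactic acid | C[C@@H](O)C(=O)O | starting material
2 | pivaldehyde | CC(C)(C)C=O | starting material
3 | (2R,5R)-2-tert-butyl-5-methyl-1,3-dioxolan-4-one | C[C@H]1O[C@@H](C(C)(C)C)OC1=O | intermediate
4 | ethyl (S)-3-hydroxybutanoate | C[C@H](O)CC(=O)OCC | starting material
5 | tert-butyl (S)-5-hydroxy-3-oxohexanoate (not isolated) | C[C@H](O)CC(=O)CC(=O)OC(C)(C)C | intermediate
6 | (S)-4-hydroxy-6-methyl-5,6-dihydro-2H-pyran-2-one | O=C1C=C(O)C[C@H](C)O1 | intermediate
7 | (S)-6-methyl-4-[2-(trimethylsilyl)ethoxy]-5,6-dihydro-2H-pyran-2-one | O=C1C=C(OCC[Si](C)(C)C)C[C@H](C)O1 | intermediate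
8 | (S)-3-bromo-6-methyl-4-[2-(trimethylsilyl)ethoxy]-5,6-dihydro-2H-pyran-2-one | O=C1C(Br)=C(OCC[Si](C)(C)C)C[C@H](C)O1 | intermediate
9 | (S,E)-6-methyl-3-(3-oxobut-1-en-1-yl)-4-[2-(trimethylsilyl)ethoxy]-5,6-dihydro-2H-pyran-2-one | CC(=O)/C=C/C1=C(OCC[Si](C)(C)C)C[C@H](C)OC1=O | intermediate
10 | lithium (2R)-2-tert-butyl-5-methyl-1,3-dioxol-4-olate, the enolate of 3 (not isolated) | [Li+].CC1=C([O-])O[C@H](C(C)(C)C)O1 | intermediate
11 | lithium (Z)-enolate of (2R,5S)-2-tert-butyl-5-methyl-5-[(1R)-1-Lac-3-oxobutyl]-1,3-dioxolan-4-one (not isolated) | [Li+].C/C([O-])=C/[C@@H]([C@]1(C)O[C@@H](C(C)(C)C)OC1=O)C2=C(OCC[Si](C)(C)C)C[C@H](C)OC2=O | intermediate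
12 | (4S,5R)-4-hydroxy-4-methyl-5-Lac-cyclohexane-1,3-dione | O=C1CC(=O)[C@@](C)(O)[C@@H](C2=C(OCC[Si](C)(C)C)C[C@H](C)OC2=O)C1 | intermediate
13 | (5R,6S)-2-chloro-3,6-dihydroxy-6-methyl-5-Lac-cyclohex-2-en-1-one | OC1=C(Cl)C(=O)[C@@](C)(O)[C@@H](C2=C(OCC[Si](C)(C)C)C[C@H](C)OC2=O)C1 | intermediate
14 | (4S,5R)-2-chloro-4-hydroxy-4-methyl-5-Lac-3-oxocyclohex-1-en-1-yl trifluoromethanesulfonate | O=S(=O)(OC1=C(Cl)C(=O)[C@@](C)(O)[C@@H](C2=C(OCC[Si](C)(C)C)C[C@H](C)OC2=O)C1)C(F)(F)F | intermediate
15 | (S)-2-methylbutan-1-ol | CC[C@H](C)CO | starting material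
16 | (S)-2-methylbutanal (not isolated) | CC[C@H](C)C=O | intermediate
17 | (S,E)-2,4-dimethylhex-2-enal | CC[C@H](C)/C=C(C)/C=O | intermediate
18 | trimethyl[(3E,5E,7S)-5,7-dimethylnona-3,5-dien-1-yn-1-yl]silane | CC[C@H](C)/C=C(C)/C=C/C#C[Si](C)(C)C | intermediate
19 | (3E,5E,7S)-5,7-dimethylnona-3,5-dien-1-yne | CC[C@H](C)/C=C(C)/C=C/C#C | intermediate
20 | (5R,6S)-2-chloro-3-[(3E,5E,7S)-5,7-dimethylnona-3,5-dien-1-yn-1-yl]-6-hydroxy-6-methyl-5-Lac-cyclohex-2-en-1-one | CC[C@H](C)/C=C(C)/C=C/C#CC1=C(Cl)C(=O)[C@@](C)(O)[C@@H](C2=C(OCC[Si](C)(C)C)C[C@H](C)OC2=O)C1 | intermediate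
21 | (4Z,5R,6S)-2-chloro-4-[(dimethylamino)methylidene]-3-[(3E,5E,7S)-5,7-dimethylnona-3,5-dien-1-yn-1-yl]-6-hydroxy-6-methyl-5-Lac-cyclohex-2-en-1-one (not isolated; enamine geometry of no consequence) | CC[C@H](C)/C=C(C)/C=C/C#CC1=C(Cl)C(=O)[C@@](C)(O)[C@@H](C2=C(OCC[Si](C)(C)C)C[C@H](C)OC2=O)/C1=C/N(C)C | intermediate
22 | (4Z,5R,6S)-2-chloro-3-[(3E,5E,7S)-5,7-dimethylnona-3,5-dien-1-yn-1-yl]-6-hydroxy-4-(hydroxymethylidene)-6-methyl-5-Lac-cyclohex-2-en-1-one | CC[C@H](C)/C=C(C)/C=C/C#CC1=C(Cl)C(=O)[C@@](C)(O)[C@@H](C2=C(OCC[Si](C)(C)C)C[C@H](C)OC2=O)/C1=C/O | intermediate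
23 | (7S,8R)-5-chloro-3-[(1E,3E,5S)-3,5-dimethylhepta-1,3-dien-1-yl]-7-hydroxy-7-methyl-8-Lac-7,8-dihydro-6H-isochromen-6-one | CC[C@H](C)/C=C(C)/C=C/C1=CC2=C(Cl)C(=O)[C@@](C)(O)[C@@H](C3=C(OCC[Si](C)(C)C)C[C@H](C)OC3=O)C2=CO1 | intermediate
24 | (7S,8S)-5-chloro-3-[(1E,3E,5S)-3,5-dimethylhepta-1,3-dien-1-yl]-7-hydroxy-7-methyl-8-[(3R,6S)-6-methyl-2,4-dioxooxan-3-yl]-7,8-dihydro-6H-isochromen-6-one | CC[C@H](C)/C=C(C)/C=C/C1=CC2=C(Cl)C(=O)[C@@](C)(O)[C@@H]([C@@H]3C(=O)C[C@H](C)OC3=O)C2=CO1 | target

**Step count and risks**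

Total step count: 15. Longest linear sequence: 11 steps (from 4: steps 2–8 and 12–15).

Steps most likely to fail:

Step 6 (Proposed new method). The enolate may take a proton from the methyl ketone or add 1,2 instead of attacking C8; the adduct enolate may acylate on oxygen or fail to equilibrate to the terminal enolate; and the enone face may be chosen without preference. The fallback runs the two events separately with known chemistry, setting out from 3 and 9 and coming back at 12. Compound 3 is converted (LDA, TBSCl, THF/DMPU, −78 °C) into the silyl ketene acetal (2R)-2-tert-butyl-4-[(tert-butyldimethylsilyl)oxy]-5-methyl-1,3-dioxole F1. A TiCl4-promoted Mukaiyama–Michael addition of F1 to 9 (CH2Cl2, −78 °C), in which no basic species is present and the Lewis acid enforces 1,4-addition anti to tert-butyl, should give after aqueous work-up the keto dioxolanone (2R,5S)-2-tert-butyl-5-methyl-5-[(1R)-1-Lac-3-oxobutyl]-1,3-dioxolan-4-one F2, at which stage C8 epimers can be separated. Kinetic deprotonation of the methyl ketone of F2 with LDA at −78 °C gives the terminal enolate directly, and warming to 0 °C should close ring B by Claisen acylation on the dioxolanone carbonyl with loss of pivaldehyde, giving 12.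

Step 13. Deprotonation at C8a may be slow, the dimethylamine set free may add to the ynenone, or the aminomethylene group may resist mild hydrolysis. The fallback sets out from 20 and comes back at 22. Soft enolisation (TMSOTf, Et3N, CH2Cl2, 0 °C) should give the bis(trimethylsilyl) derivative of 20 with a C6 O-silyl linear dienol ether (C6=C5, C4a=C8a) and a 7-O-silyl ether F3. A vinylogous Mukaiyama reaction of F3 with trimethyl orthoformate (BF3·OEt2, CH2Cl2, −78 °C) attacks through the γ-carbon C8a, since C5 is blocked by chlorine, and should give the C8a dimethoxymethyl enone with the 7-O-trimethylsilyl ether F4 as a mixture of C8a epimers. Cold 1 M HCl in THF hydrolyses the acetal and the silyl ether and leads to 22.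

Step 8. Sulfonylation may be poorly site-selective between the oxygens on C4a and C6, or may also take place at the tertiary hydroxyl. The fallback sets out from 13 and comes back at 20. TESOTf and 2,6-lutidine (CH2Cl2, −78 → 0 °C) should give the bis(triethylsilyl) derivative of 13 (C4a enol ether and 7-O ether) F5, from which K2CO3 in MeOH at 0 °C removes only the enol silyl group to give the 7-O-triethylsilyl ether of 13 F6. The bulky silyl ether now shields the C6 oxygen and removes the free hydroxyl, so Tf2O and Et3N at −78 °C should give the 7-O-triethylsilyl ether of triflate 14 F7. Sonogashira coupling of F7 with 19 under the conditions of step 12 gives the 7-O-triethylsilyl ether of 20 F8, and HF·pyridine in THF at 0 °C removes the silyl ether to give 20.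

Further compounds
F1 | step 6 | (2R)-2-tert-butyl-4-[(tert-butyldimethylsilyl)oxy]-5-methyl-1,3-dioxole | CC1=C(O[Si](C)(C)C(C)(C)C)O[C@H](C(C)(C)C)O1
F2 | step 6 | (2R,5S)-2-tert-butyl-5-methyl-5-[(1R)-1-Lac-3-oxobutyl]-1,3-dioxolan-4-one | CC(=O)C[C@@H]([C@]1(C)O[C@@H](C(C)(C)C)OC1=O)C2=C(OCC[Si](C)(C)C)C[C@H](C)OC2=O
F3 | step 13 | bis(trimethylsilyl) derivative of 20 (C6 O-silyl dienol ether, 7-O-silyl ether) | CC[C@H](C)/C=C(C)/C=C/C#CC1=C[C@H](C2=C(OCC[Si](C)(C)C)C[C@H](C)OC2=O)[C@](C)(O[Si](C)(C)C)C(O[Si](C)(C)C)=C1Cl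
F4 | step 13 | C8a dimethoxymethyl derivative of 20 as its 7-O-trimethylsilyl ether (C8a epimers) | CC[C@H](C)/C=C(C)/C=C/C#CC1=C(Cl)C(=O)[C@@](C)(O[Si](C)(C)C)[C@@H](C2=C(OCC[Si](C)(C)C)C[C@H](C)OC2=O)C1C(OC)OC
F5 | step 8 | bis(triethylsilyl) derivative of 13 (C4a enol ether, 7-O ether) | CC[Si](CC)(CC)OC1=C(Cl)C(=O)[C@@](C)(O[Si](CC)(CC)CC)[C@@H](C2=C(OCC[Si](C)(C)C)C[C@H](C)OC2=O)C1
F6 | step 8 | 7-O-triethylsilyl ether of 13 | OC1=C(Cl)C(=O)[C@@](C)(O[Si](CC)(CC)CC)[C@@H](C2=C(OCC[Si](C)(C)C)C[C@H](C)OC2=O)C1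
F7 | step 8 | 7-O-triethylsilyl ether of triflate 14 | O=S(=O)(OC1=C(Cl)C(=O)[C@@](C)(O[Si](CC)(CC)CC)[C@@H](C2=C(OCC[Si](C)(C)C)C[C@H](C)OC2=O)C1)C(F)(F)F
F8 | step 8 | 7-O-triethylsilyl ether of 20 | CC[C@H](C)/C=C(C)/C=C/C#CC1=C(Cl)C(=O)[C@@](C)(O[Si](CC)(CC)CC)[C@@H](C2=C(OCC[Si](C)(C)C)C[C@H](C)OC2=O)C1
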